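Slowness after 6.00 min carries the quick number you asked for: from that reading to 15.0 min the teal flask holds target and substrate level, given a scatter of 1 percentage point. Where a forward rate and a back rate cancel, dividing one by the other removes time, and what remains, as these readings give it, is 0.558: the plateau ratio, target over substrate at standstill, an apparent equilibrium constant.

the same everywhere: substrate 10 mM
- teal: catalyst 0.66 mM; temperature 80 °C; the very flask that is asked about, followed so far
- green: catalyst 0.99 mM; temperature 65 °C; run made earlier
- flask: catalyst 0.66 mM; temperature 80 °C; time 15 min

- teal (time / min: target / %, substrate / %): 3.00: 13.4, 33.7; 6.00: 16.8, 30.8; 10.0: 16.8, 28.7; 12.0: 16.8, 29.4; 15.0: 15.0, 28.4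
- green (time / min: target / %, substrate / %): 0.500: 0, 68.7; 1.00: 0.3, 50.2; 1.33: 2.5, 42.0; 2.00: 3.5, 30.2; 3.00: 6.3, 25.4

(readings scatter by 1 percentage point)

- Tuesday's: at 15 min raise the temperature by 20 K, then wait 15 min
- Thursday's: change nothing and wait 15 min more
- Friday's: at 15 min add catalyst, 100% of the amount charged, then wait 15 min
- Saturday's: at 15 min take out 90% of the target then present, then wait 15 min

* target, in percent of the substrate first charged, at 15 min
* what to do for the largest gain in target; "none" if nothing gains more than 2 percentage points (Tuesday's / Thursday's / Friday's / Saturday's / none)
* target present, with what was taken out counted in, in percent of the substrate first charged, after Tuesday's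
* target present, with what was taken out counted in, in percent of the substrate first charged, after Saturday's

- removed target is counted in
- additions bring no volume worth counting

My reckoning puts target now at 16.4% of the charge. The green run lost substrate while target read 0% at 0.500 min, so substrate has a second, unseen outlet, and in the teal flask the part not read stood at 52.9% at 3.00 min and 56.6% at 15.0 min, which reads as exchange. Fresh catalyst changes speed, not a ratio at equilibrium, so I expect no gain from Friday's. Taking target out should let the ratio rebuild from what remains, and 6.00 min of settling is shorter than the 15 min allowed. If the pools return to their old shares of what stays in the teal flask, Saturday's gives 28.7% with the removed target counted in, my choice. The ratio was read at 80 °C, so I give no figure for Tuesday's.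

The forecast also has target now at 16.4%, but it names Friday's as best, with 16.4% after Tuesday's and 16.5% after Saturday's, on the ground that the “most likely cause is catalyst death”.

The flask gives 16.5% now and Saturday's as best with 12 points, Friday's at −0.38 points, 10.4% after Tuesday's and 28.5% after Saturday's.

    substrate ⇌ target (K = 0.560, k = 0.0830 min⁻¹, Ea = 91.0 kJ mol⁻¹, ΔH = −47.0 kJ mol⁻¹)
    target ⇌ isomer of the product (K = 3.10, k = 0.470 min⁻¹, Ea = 104 kJ mol⁻¹, ΔH = 0 kJ mol⁻¹)
    isomer of the product + catalyst ⇌ substrate + catalyst, rate k3*[catalyst]*[isomer of the product] forward; the back reaction follows from the equilibrium constant (k = 600 L mol⁻¹ min⁻¹, Ea = 66.0 kJ mol⁻¹)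
    target → over-reaction product (k = 0.00920 min⁻¹, Ea = 108 kJ mol⁻¹)
    (constants at 80 °C)

In the flask, substrate exchanged with isomer of the product over the catalyst (relaxation half-life by that step alone 0.640 min at 15.0 min) and with target (3.00 min by that step alone), and 1.50 min in the flask held 44.2% substrate, 45.9% isomer of the product and 9.78% target. Catalyst stood at 100% at 15.0 min, target over substrate read 0.553 then and 0.553 at 150 min, and over-reaction product grew from 2.05% to 20.5%. The repeat at 105 °C ended with target over substrate at 0.192.

(The numbers in the tables are calculated from invented constants; scatter was added.)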